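| flask | substrate | reagent in the second phase | remark | time | volume of the second phase over the first |
|---|---|---|---|---|---|
| Wednesday's | 0.80 M | 0.59 M | run made earlier |  |  |
| Monday's | 0.80 M | 1.3 M | run made earlier |  |  |
| flask | 0.80 M | 0.880 M |  | 4.0 h | 1.0 |

| run | time / h | target / % | crystals / % |
|---|---|---|---|
| Wednesday's | 0.833 | 15 | 7 |
| Wednesday's | 1.50 | 22 | 19 |
| Wednesday's | 2.50 | 32 | 28 |
| Wednesday's | 3.00 | 36 | 32 |
| Wednesday's | 4.00 | 44 | 37 |
| Wednesday's | 5.00 | 44 | 40 |
| Monday's | 0.417 | 14 | 6 |
| Monday's | 0.667 | 21 | 15 |
| Monday's | 1.00 | 31 | 24 |
| Monday's | 2.00 | 51 | 46 |
| Monday's | 3.00 | 67 | 61 |
| Monday's | 5.00 | 74 | 76 |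

(each reading ± 1.5 percentage points)

- amounts and yields of target count product in the second phase and crystals too
- in the second phase: reagent in the second phase, product in the second phase; everything else is in the first
- charges count per volume of the first phase; a concentration in a rate is the amount of a species over the volume of its own phase; every rate counts per litre of the first phase
- given per volume of solution although it is solid: crystals
- the earlier runs hold the two phases in the same ratio of volumes as the flask asked about

* target and product in the second phase and crystals together at 4.0 h, in percent of the substrate charged
* concentration of target in solution at 4.0 h, in percent of saturation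

- Late readings show how the books stand: Monday's run reaches 74% at 5.00 h, and Wednesday's stands at 44% at 5.00 h.
- I book one mole of reagent in the second phase per mole of substrate used; that is my assumption. Wednesday's reagent charge then covers 73.7% of the substrate, and that run's late reading stands lower.
- In the flask, c(substrate) of 0.80 M is less than c(reagent in the second phase) of 0.880 M, so substrate is the limiting reagent by charge.
- I replace each curve by its mean. I take a target reading as the substrate used, divide by the time, then divide by the straight means of c(substrate) and c(reagent in the second phase), each running from its charge to its charge less what is used.
- The last reading but one gives 0.341 /M/h for Wednesday's run and 0.325 /M/h for Monday's. I carry their average, 0.333 /M/h, as the mean pace.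
- To check the error, I reckon Monday's last reading back: the mean pace gives 88.2% against 74%. So the mean pace overshoots at that late reading.
- For the flask at 4.0 h, the mean pace gives 59.8% of the substrate charged as used.
- Total less crystals in Wednesday's last reading is 4 percentage points, with a scatter of 1.5 points per reading, so I commit to no saturation figure.
- The forecast says 55%, lower than mine, and 125% of saturation. Of the second it writes: “This estimate is poorly determined”.
- The flask gives 56.6% and 149% of saturation. At 4.00 h its books close with substrate 39%, target with its forms 56.6%, decomposed product 2.97% and isomer of the product 1.20%. My 59.8% of substrate used stands 0.99 points below the flask's 61.0%, and decomposed product and isomer of the product together hold 4.2 points of that. Reckoned on the substrate used, this flask's mean pace is 0.343 /M/h, against 0.333 /M/h from the target readings of the runs.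

    reagent in the reaction phase ⇌ reagent in the second phase, rate k1*([reagent in the reaction phase] - [reagent in the second phase]/K1) per volume of the first phase (partition coefficient = 1.20, kL = 7.60 × 10⁻⁴ /s)
    substrate + reagent in the reaction phase → target (k = 2.80 × 10⁻⁴ /M/s)
    target ⇌ product in the second phase, rate k3*([target] - [product in the second phase]/K3) per volume of the first phase (partition coefficient = 0.160, kL = 1.00 × 10⁻⁴ /s)
    target → decomposed product (k = 5.30 × 10⁻⁵ /s)
    crystals ⇌ target, rate k5*(cs5 - [target]) while solid is left; crystals form when [target] > cs5 (solubility = 16.0 mM, k = 0.00190 /s)
    target ⇌ isomer of the product (K = 0.390, k = 5.00 × 10⁻⁵ /s)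

- For the same flask read at 2.5 h, the mean pace gives 45.1% of the substrate charged as used. That flask gives 44.4% of target with its forms, with 52.4% of the substrate left.

(The data were generated by integration with made-up constants; noise was put on by code.)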